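**Retrosynthetic overview**
- Target ⇐ vinyl dimethyl ester (thiolate O-demethylation last); the vinyl group ⇐ CH2OH (oxidation, Wittig).
- Ring C (oxane, C–O bond at the methyl-bearing ring-fusion carbon) ⇐ acid-mediated cycloetherification of a tertiary alcohol onto an exocyclic methylene of ring B.
- Ring B ⇐ key ring expansion: 1,2-shift of the quaternary ring carbon in a 1-alkynylcyclopentanol, giving a 2-alkylidenecyclohexanone.
- Cyclopentanone ⇐ 2-methylcyclopent-2-enone + isobutyrate silyl ketene acetal + bromoacetate (enantioselective Mukaiyama–Michael addition, then alkylation; sets the two contiguous ring stereocentres).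
- Alkyne side chain ⇐ (S)-2-methylglycidol + acetylide (sets the ether-bearing quaternary centre). Ring order: cyclopentane → ring B (by expansion) → ring C.

Note: some CIP descriptors change between intermediates (for example 2S in 15, 2R in 16) only because substituent priorities change; no centre is inverted once set.

Assumption: the enantiomer of the step 2 catalyst that gives the 1R adduct is taken to be (S); if the facial sense is the opposite, the (R) catalyst is used.

**Step 1**
Reactants: 1 methyl 2-methylpropanoate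
Product: 3 1-methoxy-2-methyl-1-(trimethylsilyloxy)prop-1-ene, via lithium ester enolate 2 (not isolated)
Conditions: LiN(i-Pr)2, THF, −78 °C; Me3SiCl, −78 °C → rt; distil
Reagents that add atoms: chlorotrimethylsilane, C[Si](C)(C)Cl
Why: Kinetic ester enolisation and O-silylation (silyl ketene acetal formation); no stereocentre is formed because the enol carbon carries two methyl groups.

**Step 2**
Reactants: 3 1-methoxy-2-methyl-1-(trimethylsilyloxy)prop-1-ene; 4 2-methylcyclopent-2-en-1-one; 5 methyl bromoacetate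
Product: 8 methyl 2-[(1R,2S)-2-(2-methoxy-2-oxoethyl)-2-methyl-3-oxocyclopentyl]-2-methylpropanoate, via silyl enol ether 6 (not isolated), via ammonium enolate 7 (not isolated)
Conditions: (S)-tetrahydro-1-(2-methylphenyl)-3,3-diphenyl-1H,3H-pyrrolo[1,2-c][1,3,2]oxazaborole·HN(SO2CF3)2 (10 mol %), Ph3PO (25 mol %), toluene, −20 °C; then BnMe3N+ F−, 5, THF, 4 Å MS, −20 °C → rt
Reagents that add atoms: none
Why: Catalytic enantioselective Mukaiyama–Michael addition with a chiral oxazaborolidinium Lewis acid, which shields one enone face and sets C1 (R); the fluoride-released enolate is then alkylated regiospecifically by bromoacetate anti to the bulky C1 substituent, setting the quaternary C2 (S) trans (conjugate addition–enolate alkylation).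

**Step 3**
Reactants: 9 [(2S)-2-methyloxiran-2-yl]methanol
Product: 10 (2R)-2-methylpent-4-yne-1,2-diol
Conditions: LiC≡CH·H2NCH2CH2NH2, DMSO, 15 °C → rt; H2O
Reagents that add atoms: lithium acetylide–ethylenediamine complex, [Li+].[C-]#C.NCCN
Why: SN2 epoxide opening by acetylide at the unsubstituted CH2 (the Payne equilibrium is degenerate and returns the same enantiomer); the quaternary carbinol centre is untouched, and its descriptor changes from S to R by priority only.

**Step 4**
Reactants: 10 (2R)-2-methylpent-4-yne-1,2-diol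
Product: 11 (4R)-2,2,4-trimethyl-4-(prop-2-yn-1-yl)-1,3-dioxolane
Conditions: Me2C(OMe)2, PPTS (cat.), acetone, rt
Reagents that add atoms: 2,2-dimethoxypropane, COC(C)(C)OC
Why: Acid-catalysed transketalisation protects the 1,2-diol as its acetonide; no stereocentre is affected.

**Step 5**
Reactants: 11 (4R)-2,2,4-trimethyl-4-(prop-2-yn-1-yl)-1,3-dioxolane; 8 methyl 2-[(1R,2S)-2-(2-methoxy-2-oxoethyl)-2-methyl-3-oxocyclopentyl]-2-methylpropanoate
Product: 13 methyl 2-[(1R,2S,3S)-3-hydroxy-2-(2-methoxy-2-oxoethyl)-2-methyl-3-{3-[(4R)-2,2,4-trimethyl-1,3-dioxolan-4-yl]prop-1-yn-1-yl}cyclopentyl]-2-methylpropanoate, via lithium acetylide 12 (not isolated)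
Conditions: n-BuLi, THF, −78 °C; then 8, −78 → −40 °C; AcOH, −78 °C
Reagents that add atoms: none
Why: 1,2-Addition of a lithium acetylide to the ketone, which is faster than ester attack at −78 °C; attack on the face away from the C1 side chain is expected to give the 3S carbinol (hydroxyl cis to the 2-methyl, so no lactone forms), and this centre becomes the carbonyl carbon in step 6.

**Step 6**
Reactants: 13 methyl 2-[(1R,2S,3S)-3-hydroxy-2-(2-methoxy-2-oxoethyl)-2-methyl-3-{3-[(4R)-2,2,4-trimethyl-1,3-dioxolan-4-yl]prop-1-yn-1-yl}cyclopentyl]-2-methylpropanoate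
Product: 14 methyl 2-[(1R,2S,3E)-2-(2-methoxy-2-oxoethyl)-2-methyl-4-oxo-3-{2-[(4R)-2,2,4-trimethyl-1,3-dioxolan-4-yl]ethylidene}cyclohexyl]-2-methylpropanoate
Conditions: [(4-CF3C6H4)3P]AuCl (5 mol %), AgSbF6 (5 mol %), CH2Cl2, 4 Å MS, rt → 40 °C
Reagents that add atoms: none
Why: Proposed new method: cationic monovalent gold π-activates the alkyne, the quaternary ring carbon C2 shifts from the carbinol carbon to the proximal alkyne carbon anti to gold with retention at C2, the oxocarbenium collapses to the ketone and protodeauration gives the E-enone; the closest known reaction is the strain-driven gold-catalysed ring expansion of 1-alkynylcyclobutanols and 1-alkynylcyclopropanols, whereas here the drive is the high migratory aptitude of a quaternary carbon, relief of the eclipsed vicinal fully substituted carbons of the five-ring and enone conjugation, with an electron-poor phosphine and dry CH2Cl2 to hold back Meyer–Schuster isomerisation.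

**Step 7**
Reactants: 14 methyl 2-[(1R,2S,3E)-2-(2-methoxy-2-oxoethyl)-2-methyl-4-oxo-3-{2-[(4R)-2,2,4-trimethyl-1,3-dioxolan-4-yl]ethylidene}cyclohexyl]-2-methylpropanoate
Product: 15 methyl 2-[(1R,2S,3R)-2-(2-methoxy-2-oxoethyl)-2-methyl-4-oxo-3-{2-[(4R)-2,2,4-trimethyl-1,3-dioxolan-4-yl]ethyl}cyclohexyl]-2-methylpropanoate
Conditions: H2 (1–3 atm), Pd/C, EtOAc, rt
Reagents that add atoms: none
Why: Heterogeneous hydrogenation of the exocyclic enone C=C (the only alkene present); H2 adds from the face opposite the axial 2-methyl group and gives 3R with the side chain equatorial, which is also the thermodynamic epimer next to the ketone.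

**Step 8**
Reactants: 15 methyl 2-[(1R,2S,3R)-2-(2-methoxy-2-oxoethyl)-2-methyl-4-oxo-3-{2-[(4R)-2,2,4-trimethyl-1,3-dioxolan-4-yl]ethyl}cyclohexyl]-2-methylpropanoate
Product: 16 methyl 2-[(1R,2R,3S)-2-(2-methoxy-2-oxoethyl)-2-methyl-4-methylidene-3-{2-[(4R)-2,2,4-trimethyl-1,3-dioxolan-4-yl]ethyl}cyclohexyl]-2-methylpropanoate
Conditions: Ph3PCH3Br, KOt-Bu, THF, 0 °C; then 15, rt → 50 °C
Reagents that add atoms: methylenetriphenylphosphorane, C=P(c1ccccc1)(c1ccccc1)c1ccccc1
Why: Wittig methylenation of the ketone, which is more electrophilic than the two esters; the adjacent stereocentre is already the thermodynamic one, so base-induced epimerisation cannot erode it.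

**Step 9**
Reactants: 16 methyl 2-[(1R,2R,3S)-2-(2-methoxy-2-oxoethyl)-2-methyl-4-methylidene-3-{2-[(4R)-2,2,4-trimethyl-1,3-dioxolan-4-yl]ethyl}cyclohexyl]-2-methylpropanoate
Product: 18 methyl 2-[(2R,4aR,5S,6R,8aR)-2-(hydroxymethyl)-5-(2-methoxy-2-oxoethyl)-2,5,8a-trimethyloctahydro-2H-chromen-6-yl]-2-methylpropanoate, via diol 17 (not isolated)
Conditions: AcOH/H2O/THF, 40 °C; evaporate; TsOH·H2O (10 mol %), MeNO2, rt
Reagents that add atoms: none
Why: Acetonide hydrolysis, then Brønsted-acid Markovnikov hydroalkoxylation (cationic cycloetherification): the tertiary cation at the methylidene carbon is trapped by the tertiary hydroxyl through a six-membered chair on the face opposite the axial angular methyl, giving the trans-fused oxane with C8a R (ring oxygen equatorial, methyl axial).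

**Step 10**
Reactants: 18 methyl 2-[(2R,4aR,5S,6R,8aR)-2-(hydroxymethyl)-5-(2-methoxy-2-oxoethyl)-2,5,8a-trimethyloctahydro-2H-chromen-6-yl]-2-methylpropanoate
Product: 19 methyl 2-[(2R,4aR,5S,6R,8aR)-2-formyl-5-(2-methoxy-2-oxoethyl)-2,5,8a-trimethyloctahydro-2H-chromen-6-yl]-2-methylpropanoate
Conditions: Dess–Martin periodinane, CH2Cl2, rt
Reagents that add atoms: none
Why: Dess–Martin oxidation of the primary alcohol; the aldehyde has no α-hydrogen, so the adjacent quaternary ether centre cannot epimerise.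

**Step 11**
Reactants: 19 methyl 2-[(2R,4aR,5S,6R,8aR)-2-formyl-5-(2-methoxy-2-oxoethyl)-2,5,8a-trimethyloctahydro-2H-chromen-6-yl]-2-methylpropanoate
Product: 20 methyl 2-[(2R,4aR,5S,6R,8aR)-2-ethenyl-5-(2-methoxy-2-oxoethyl)-2,5,8a-trimethyloctahydro-2H-chromen-6-yl]-2-methylpropanoate
Conditions: Ph3PCH3Br, KOt-Bu, THF, 0 °C; then 19, 0 °C → rt
Reagents that add atoms: methylenetriphenylphosphorane, C=P(c1ccccc1)(c1ccccc1)c1ccccc1
Why: Wittig methylenation of the aldehyde installs the vinyl group; no stereocentre is touched.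

**Step 12**
Reactants: 20 methyl 2-[(2R,4aR,5S,6R,8aR)-2-ethenyl-5-(2-methoxy-2-oxoethyl)-2,5,8a-trimethyloctahydro-2H-chromen-6-yl]-2-methylpropanoate
Product: 21 2-[(2R,4aR,5S,6R,8aR)-5-(carboxymethyl)-2-ethenyl-2,5,8a-trimethyloctahydro-2H-chromen-6-yl]-2-methylpropanoic acid
Conditions: NaSEt, DMF, 100 °C; then aq. HCl to pH 3
Reagents that add atoms: none
Why: SN2 O-demethylation of both methyl esters by thiolate, which attacks the methyl carbon and so is insensitive to the hindrance of the neopentyl-type ester; the tertiary allylic ether and all stereocentres are untouched.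

**Compound list**
1 | methyl 2-methylpropanoate | CC(C)C(=O)OC | starting material
2 | lithium 1-methoxy-2-methylprop-1-en-1-olate | [Li+].COC([O-])=C(C)C | intermediate
3 | 1-methoxy-2-methyl-1-(trimethylsilyloxy)prop-1-ene | COC(O[Si](C)(C)C)=C(C)C | intermediate
4 | 2-methylcyclopent-2-en-1-one | CC1=CCCC1=O | starting material
5 | methyl bromoacetate | COC(=O)CBr | starting material
6 | methyl 2-methyl-2-[(1R)-2-methyl-3-(trimethylsilyloxy)cyclopent-2-en-1-yl]propanoate | CC1=C(O[Si](C)(C)C)CC[C@H]1C(C)(C)C(=O)OC | intermediate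
7 | benzyltrimethylammonium (3R)-3-(1-methoxy-2-methyl-1-oxopropan-2-yl)-2-methylcyclopent-1-en-1-olate | CC1=C([O-])CC[C@H]1C(C)(C)C(=O)OC.C[N+](C)(C)Cc1ccccc1 | intermediate
8 | methyl 2-[(1R,2S)-2-(2-methoxy-2-oxoethyl)-2-methyl-3-oxocyclopentyl]-2-methylpropanoate | COC(=O)C[C@]1(C)C(=O)CC[C@H]1C(C)(C)C(=O)OC | intermediate
9 | [(2S)-2-methyloxiran-2-yl]methanol | C[C@]1(CO)CO1 | starting material
10 | (2R)-2-methylpent-4-yne-1,2-diol | C[C@](O)(CO)CC#C | intermediate
11 | (4R)-2,2,4-trimethyl-4-(prop-2-yn-1-yl)-1,3-dioxolane | C#CC[C@]1(C)COC(C)(C)O1 | intermediate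
12 | lithium 3-[(4R)-2,2,4-trimethyl-1,3-dioxolan-4-yl]prop-1-yn-1-ide | [Li+].[C-]#CC[C@]1(C)COC(C)(C)O1 | intermediate
13 | methyl 2-[(1R,2S,3S)-3-hydroxy-2-(2-methoxy-2-oxoethyl)-2-methyl-3-{3-[(4R)-2,2,4-trimethyl-1,3-dioxolan-4-yl]prop-1-yn-1-yl}cyclopentyl]-2-methylpropanoate | COC(=O)C[C@]1(C)[C@](O)(C#CC[C@]2(C)COC(C)(C)O2)CC[C@H]1C(C)(C)C(=O)OC | intermediate
14 | methyl 2-[(1R,2S,3E)-2-(2-methoxy-2-oxoethyl)-2-methyl-4-oxo-3-{2-[(4R)-2,2,4-trimethyl-1,3-dioxolan-4-yl]ethylidene}cyclohexyl]-2-methylpropanoate | COC(=O)C[C@]1(C)/C(=C\C[C@]2(C)COC(C)(C)O2)C(=O)CC[C@H]1C(C)(C)C(=O)OC | intermediate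
15 | methyl 2-[(1R,2S,3R)-2-(2-methoxy-2-oxoethyl)-2-methyl-4-oxo-3-{2-[(4R)-2,2,4-trimethyl-1,3-dioxolan-4-yl]ethyl}cyclohexyl]-2-methylpropanoate | COC(=O)C[C@]1(C)[C@@H](CC[C@]2(C)COC(C)(C)O2)C(=O)CC[C@H]1C(C)(C)C(=O)OC | intermediate
16 | methyl 2-[(1R,2R,3S)-2-(2-methoxy-2-oxoethyl)-2-methyl-4-methylidene-3-{2-[(4R)-2,2,4-trimethyl-1,3-dioxolan-4-yl]ethyl}cyclohexyl]-2-methylpropanoate | COC(=O)C[C@]1(C)[C@@H](CC[C@]2(C)COC(C)(C)O2)C(=C)CC[C@H]1C(C)(C)C(=O)OC | intermediate
17 | methyl 2-[(1R,2R,3S)-3-[(3R)-3,4-dihydroxy-3-methylbutyl]-2-(2-methoxy-2-oxoethyl)-2-methyl-4-methylidenecyclohexyl]-2-methylpropanoate | COC(=O)C[C@]1(C)[C@@H](CC[C@@](C)(O)CO)C(=C)CC[C@H]1C(C)(C)C(=O)OC | intermediate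
18 | methyl 2-[(2R,4aR,5S,6R,8aR)-2-(hydroxymethyl)-5-(2-methoxy-2-oxoethyl)-2,5,8a-trimethyloctahydro-2H-chromen-6-yl]-2-methylpropanoate | OC[C@@]1(C)CC[C@@H]2[C@@](C)(CC(=O)OC)[C@H](C(C)(C)C(=O)OC)CC[C@@]2(C)O1 | intermediate
19 | methyl 2-[(2R,4aR,5S,6R,8aR)-2-formyl-5-(2-methoxy-2-oxoethyl)-2,5,8a-trimethyloctahydro-2H-chromen-6-yl]-2-methylpropanoate | O=C[C@@]1(C)CC[C@@H]2[C@@](C)(CC(=O)OC)[C@H](C(C)(C)C(=O)OC)CC[C@@]2(C)O1 | intermediate
20 | methyl 2-[(2R,4aR,5S,6R,8aR)-2-ethenyl-5-(2-methoxy-2-oxoethyl)-2,5,8a-trimethyloctahydro-2H-chromen-6-yl]-2-methylpropanoate | C=C[C@@]1(C)CC[C@@H]2[C@@](C)(CC(=O)OC)[C@H](C(C)(C)C(=O)OC)CC[C@@]2(C)O1 | intermediate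
21 | 2-[(2R,4aR,5S,6R,8aR)-5-(carboxymethyl)-2-ethenyl-2,5,8a-trimethyloctahydro-2H-chromen-6-yl]-2-methylpropanoic acid | C=C[C@@]1(C)CC[C@@H]2[C@@](C)(CC(=O)O)[C@H](C(C)(C)C(=O)O)CC[C@@]2(C)O1 | target

**Step count and risks**
Total step count: 12 (ten in the main line, two for the alkyne side chain). Longest linear sequence: 10 steps (1 → 21 through steps 1, 2 and 5–12; the branch from 9 through steps 3, 4 and 5–12 is equally long).

The three steps most likely to fail:

Step 6 (the proposed new ring expansion). The unstrained cyclopentanol may not migrate fast enough, and Meyer–Schuster isomerisation or attack of an ester carbonyl on the activated alkyne could win. The fallback uses known chemistry, sets out from 13 and comes back at 15. Semi-hydrogenation of 13 (H2, Pd/CaCO3 poisoned with Pb(OAc)2, quinoline) gives the (Z)-allylic alcohol methyl 2-[(1R,2S,3R)-3-hydroxy-2-(2-methoxy-2-oxoethyl)-2-methyl-3-{(1Z)-3-[(4R)-2,2,4-trimethyl-1,3-dioxolan-4-yl]prop-1-en-1-yl}cyclopentyl]-2-methylpropanoate F1. N-Bromosuccinimide in CH2Cl2 at −20 °C then triggers the bromonium-induced semipinacol ring expansion, with the same quaternary carbon migrating anti to bromine, to give the β-bromo ketone methyl 2-[(1R,2S,3R)-3-{(1R)-1-bromo-2-[(4R)-2,2,4-trimethyl-1,3-dioxolan-4-yl]ethyl}-2-(2-methoxy-2-oxoethyl)-2-methyl-4-oxocyclohexyl]-2-methylpropanoate F2. Radical debromination (Bu3SnH, AIBN, benzene, 80 °C) delivers 15 directly, so step 7 is not needed.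

Step 2 (enantioselective Mukaiyama–Michael addition and alkylation). This catalyst class is established for this ketene acetal with cyclic enones, but the α-methyl five-ring enone may react slowly or with lower enantioselectivity. The fallback sets out from 1 (with 4 and 5) and comes back at 8. Ester 1 is deprotonated with LiN(i-Pr)2 in THF at −78 °C and added 1,4 to 4 (−78 → −20 °C), and the enolate is alkylated in the same flask with 5 and HMPA. This gives the racemic trans keto diester methyl 2-[(1RS,2SR)-2-(2-methoxy-2-oxoethyl)-2-methyl-3-oxocyclopentyl]-2-methylpropanoate F3, which is resolved by preparative chromatography on a chiral stationary phase to give 8.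

Step 9 (cationic cycloetherification). Isomerisation of the exocyclic alkene into the ring, or capture by the primary hydroxyl, could lower the yield or the trans selectivity.

**Further compounds**
F1 | step 6 | methyl 2-[(1R,2S,3R)-3-hydroxy-2-(2-methoxy-2-oxoethyl)-2-methyl-3-{(1Z)-3-[(4R)-2,2,4-trimethyl-1,3-dioxolan-4-yl]prop-1-en-1-yl}cyclopentyl]-2-methylpropanoate | COC(=O)C[C@]1(C)[C@](O)(/C=C\C[C@]2(C)COC(C)(C)O2)CC[C@H]1C(C)(C)C(=O)OC
F2 | step 6 | methyl 2-[(1R,2S,3R)-3-{(1R)-1-bromo-2-[(4R)-2,2,4-trimethyl-1,3-dioxolan-4-yl]ethyl}-2-(2-methoxy-2-oxoethyl)-2-methyl-4-oxocyclohexyl]-2-methylpropanoate | COC(=O)C[C@]1(C)[C@@H]([C@H](Br)C[C@]2(C)COC(C)(C)O2)C(=O)CC[C@H]1C(C)(C)C(=O)OC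
F3 | step 2 | racemic methyl 2-[(1RS,2SR)-2-(2-methoxy-2-oxoethyl)-2-methyl-3-oxocyclopentyl]-2-methylpropanoate | COC(=O)C[C@]1(C)C(=O)CC[C@H]1C(C)(C)C(=O)OC.COC(=O)C[C@@]1(C)C(=O)CC[C@@H]1C(C)(C)C(=O)OC
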